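## Structural features

The target, (2S,3R,6S,8S,9S)-2,8-dibromo-9-chloro-1,1,9-trimethyl-5-methylidenespiro[5.5]undecan-3-ol, is a chamigrane-type C15 skeleton in which two cyclohexane rings share the quaternary carbon C6. Ring A runs C6–C1(Me)2–C2H(Br)–C3H(OH)–C4H2–C5(=CH2), and ring B runs C6–C7H2–C8H(Br)–C9(Me)(Cl)–C10H2–C11H2, so that C9 is 1,4 to C6. Four of the five stereocentres form two adjacent pairs, C2/C3 (Br and OH cis) and C8/C9 (Br and Cl trans), and these pairs communicate only through the fifth, C6; seen from C6, chlorine lies on the side of C5 and the ring B bromine on the side of C1. The fully substituted C1 is bonded directly to the quaternary C6, which makes this the most congested bond of the molecule. The fragile groups are the β-bromo tertiary chloride (ionisation, E2, reductive elimination by zinc metal, cuprates or lithium reagents), the cis bromohydrin (epoxide formation with base) and the exocyclic alkene (migration into the ring under acid). The real difficulty is therefore twofold: relating the ring B halogens to the unsymmetrical substitution of C6, and building C1 next to C6. The key step exploits the 1,4 relation of C6 and C9 in ring B: a carboxyl carbon on C6 (the future C5) can reach C9 through oxygen, so a bridging δ-lactone formed by bromolactonisation of a 1,1-diacid fixes C6, C8 and C9 in one event and holds the C9–O bond as the place for chlorine.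

## Logic of the disconnections

19 ⇒ 18. The C3–C4 bond of ring A is cut and the hydroxyl hydrogen is returned to the exocyclic carbon. The 1,3 relation of hydroxyl and exocyclic methylene is the retron of a type 2 carbonyl-ene reaction. Ring A and the C3 stereocentre disappear, leaving an aldehyde and an isopropenyl group on C6. The forward step must pass through a chair with axial oxygen and equatorial bromine, and its Lewis acid must leave the tertiary chloride alone.

18 ⇒ 17. The C2–Br bond is cut. C2 is the α-carbon of an aldehyde, the one position where a chiral amine catalyst can set a C–Br centre that has no ring to control it. One stereocentre is removed and the arm becomes a plain aldehyde. The forward step needs catalyst control over the resident centres and a bromine donor that ignores the alkene.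

17 ⇒ 16 ⇒ 15. No skeletal bond is cut; the aldehyde is traced back through the primary alcohol to its acetate. The reason is that an aldehyde cannot survive methylenation or thionyl chloride, whereas an acetate can. The gain is a robust two-carbon arm that needs no attention in the preceding steps. The forward deacetylation and oxidation must be non-basic because of the bromochloride.

15 ⇒ 14. The C=CH2 bond of the isopropenyl group is cut to a methyl ketone. A ketone is what an acyl chloride delivers, so the alkene is traced to a carbonyl carbon that comes from the lactone. The forward methylenation must be non-basic and must prefer the ketone to the acetate.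

14 ⇒ 13 ⇒ 12. The acetyl C–CH3 bond and the C9–Cl bond are cut and C9 is reconnected through oxygen to the acyl carbon. The lactone is the latent form of both groups. Ring B becomes a rigid bicycle in which bromine cannot eliminate, and the sensitive bromochloride is absent from all earlier steps. The forward step must replace oxygen by chlorine with retention.

12 ⇒ 11. The O–CH2 bond of the acetate is cut and the CH2 carbon is rejoined to the acetyl carbon (Baeyer–Villiger retron). This allows the most reliable radical acceptor to be used in the step before and then trimmed by one carbon. The forward oxidation must make the primary alkyl group migrate in preference to methyl.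

11 ⇒ 9 + 10. The bond between the gem-dimethyl carbon and its CH2 neighbour is cut. The hindered carbon becomes a tertiary radical generated from an isopropenyl group, and the partner is the unhindered terminus of an enone. The vicinal quaternary pair is thereby reduced to an alkene on a bridgehead. The radical must add faster than it is reduced.

9 ⇒ 8 ⇒ 7 ⇒ 6. The C=CH2 and C–CH3 bonds are cut back to the free carboxyl group. This is the group the key step leaves untouched, so no protecting group is needed and the arm starts from a function that is already in place. The forward steps must distinguish the acid-derived carbonyl from the lactone.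

6 ⇒ 4 + 5. The C–Br bond and the lactone C–O bond are cut. Three stereocentres and one ring are removed and the precursor is achiral. The forward step must select one of two enantiotopic carboxyl groups (coupled to one alkene face) and the tertiary over the secondary alkene carbon.

4 ⇒ 3 ⇒ 1 + 2. One C–CO2 bond is cut. Acylation of an ester enolate with 2 gives the geminal diester and hydrolysis gives the diacid, so the precursor is reached from a simple cyclohexene ester. The enolate must be acylated on carbon, and the malonic acid must not be heated.

## Other disconnections considered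

Alternative 1: The spiro carbon–C7 bond is cut. In the forward direction a zerovalent palladium catalyst (Pd2(dba)3 with a chiral diphosphine) would ionise the (Z)-allylic carbonate of phenol A2, and the para carbon of the phenoxide would attack the CH2 terminus to give spirotrienone A1.
- In its favour: one catalytic step creates the spiro centre and ring B with the alkene and methyl group in place. Ring A arrives with oxygen on C3 and a handle on every carbon.
- Against it here: the ring B halogens would have to be added across the C8=C9 alkene of A1 or a later compound by an intermolecular bromochlorination. Regiochemistry (chlorine at the tertiary carbon) is reliable. For the facial sense, conformational analysis predicts diaxial opening through the half-chair with the bulkier C1 branch equatorial, which would place chlorine trans to C5, the opposite of what is needed. The gem-dimethyl group would also require conjugate methyl addition at a β-carbon adjacent to the spiro centre.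
- Comparison: on step economy to the carbon skeleton A1 is better than the chosen plan, and in setting C6 catalytically it is its equal. On structure the chosen plan is stronger, because bridge 6 ties C8 and C9 to C6 by geometry and not by a facial preference. Mechanistically both rely on an enantioselective step with limited precedent for the exact substrate.

Alternative 2: The bond from the spiro carbon to the future C5 is cut. In the forward direction the dirhodium tetraacetate (Rh2(OAc)4) carbenoid from diazo keto ester A4 would insert into the tertiary ring C–H bond to give spiro[4.5]decene keto ester A3.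
- In its favour: the C1–C6 bond and the gem-dimethyl group are present from the start, since A4 derives from (S)-limonene A5. Insertion into a C–H bond proceeds with retention, so the configuration of C6 comes from the chiral pool. On this point the alternative is better than the chosen plan, which spends four steps (4 to 7) on the same bond region.
- Against it here: ring A is formed as a cyclopentanone and needs a regioselective one-carbon expansion before C3, C4 and C5 can be functionalised. The carbenoid can also attack the ring alkene or allylic C–H bonds. The ring B halogens again depend on a late bromochlorination with the unfavourable facial bias described for Alternative 1.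
- Comparison: on the stereochemistry of C6 the two plans are equal in reliability of principle (stereospecific transfer against catalyst control). The chosen plan is stronger for C8/C9, and the alternative is stronger for C1.

Alternative 3: The C1–C6 bond and the C4–C5 bond are cut. In the forward direction the lithiated nitrile A7 would add to the β-carbon of mesityl oxide A8, and the methyl ketone enolate would then close onto the nitrile (Thorpe-type) to give enaminone A6.
- In its favour: two inexpensive components deliver all ring A carbons, the gem-dimethyl group next to the spiro carbon and oxygen on C3 in one operation. In convergence and cost this is better than the chosen plan.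
- Against it here: A6 is achiral. C6 becomes stereogenic only when ring B is desymmetrised, so an enantioselective enolisation or similar would be needed in addition to the diastereocontrol of C8/C9 and C2/C3. The conjugate addition of a tertiary carbanion to a β,β-disubstituted enone is sterically demanding and reversible.
- Comparison: both plans must form the vicinal quaternary pair. The alternative does it by an ionic addition that is sensitive to crowding, the chosen plan by a radical addition to an unhindered acceptor that is not. The chosen plan fixes three stereocentres in its key step whereas A6 fixes none.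

Key step: step 3

Remarks on the chemistry (assumptions):
- The sense of induction of (DHQD)2PHAL in step 3 is taken to give 6 as drawn; if it is the opposite, the pseudo-enantiomeric (DHQ)2PHAL is used.
- The (S)-diarylprolinol silyl ether in step 12 is taken to deliver bromine to the enamine face that gives the 2S bromide, as the steric shielding model predicts; if it is the opposite, the (R)-catalyst is used.
- The configuration drawn for 6 corresponds atom by atom to ring B of the target (oxygen syn to the lactone carbonyl carbon, bromine anti to oxygen), so the structure of the key-step product needs no correction.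
- The diacid 4 is used unprotected, since two free and identical carboxyl groups are what makes the desymmetrisation possible.

## Route

Step 1
Reactants: 1 methyl 4-methylcyclohex-3-ene-1-carboxylate (racemic); 2 methyl chloroformate
Product: 3 dimethyl 4-methylcyclohex-3-ene-1,1-dicarboxylate
Conditions: LiN(iPr)2, THF, −78 °C; then ClCO2Me, −78 → 0 °C
Reagents that add atoms: methyl chloroformate, COC(=O)Cl
Why: Claisen-type C-acylation of a lithium ester enolate with a chloroformate. The α-carbon is tertiary, so only one acylation can occur, and the former stereocentre becomes a prochiral carbon.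

Step 2
Reactants: 3 dimethyl 4-methylcyclohex-3-ene-1,1-dicarboxylate
Product: 4 4-methylcyclohex-3-ene-1,1-dicarboxylic acid
Conditions: KOH, MeOH/H2O, 65 °C; then aq. HCl, 0 °C
Reagents that add atoms: potassium hydroxide, [K+].[OH-]
Why: Saponification of a geminal diester. The malonic acid is liberated cold and is not heated, so decarboxylation is avoided.

Step 3
Reactants: 4 4-methylcyclohex-3-ene-1,1-dicarboxylic acid; 5 N-bromosuccinimide
Product: 6 (1S,4R,6S)-6-bromo-1-methyl-3-oxo-2-oxabicyclo[2.2.2]octane-4-carboxylic acid
Conditions: NBS, (DHQD)2PHAL (10 mol %), CHCl3/toluene, −40 °C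
Reagents that add atoms: N-bromosuccinimide, O=C1CCC(=O)N1Br
Why: Proposed new method: the basic quinuclidine of the bis-cinchona catalyst should bind the diacid as a hydrogen-bonded carboxylate and relay Br+ from NBS to one face of the C3=C4 alkene, after which the carboxylate on the opposite face opens the unsymmetrical bromonium ion at the methyl-bearing C4 (Markovnikov, anti addition). The closest known reaction type is the catalytic enantioselective bromolactonisation of alkenoic acids with NBS and cinchona-derived Lewis-base catalysts, including desymmetrisations in which two enantiotopic alkenes or alkynes compete for one carboxyl group; what is new is that the enantiotopic groups are the two nucleophiles and that the lactone is bridged. One ring is closed, the δ-lactone of a 2-oxabicyclo[2.2.2]octanone; the closure is 6-exo along the C1–C6–C5 tether and 6-endo along C1–C2–C3, and it requires the reacting carboxyl in the flagpole position of a boat-like ring. The carbon that becomes the spiro centre (C4 of 6) is set by which carboxyl reacts, that is by the catalyst. The C–O carbon (C1 of 6) follows from the bridge, since oxygen must be syn to the lactone carbonyl carbon, and the C–Br carbon (C6 of 6) follows from anti opening of the bromonium ion, so all three centres derive from one face selection. The step needs enantioface selection, which the catalyst must supply (face and carboxyl are coupled, because only the carboxyl anti to bromine can close), and δ- over γ-lactone regioselection, which the methyl group secures by localising positive charge on C4. The second carboxyl cannot lactonise once the first has, so over-reaction is excluded.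

Step 4
Reactants: 6 (1S,4R,6S)-6-bromo-1-methyl-3-oxo-2-oxabicyclo[2.2.2]octane-4-carboxylic acid
Product: 8 (1S,4R,6S)-4-acetyl-6-bromo-1-methyl-2-oxabicyclo[2.2.2]octan-3-one, via bridgehead acyl chloride 7 (not isolated)
Conditions: (COCl)2, DMF (cat.), CH2Cl2, 0 °C → rt; evaporate; Me2Zn, Pd(PPh3)4 (3 mol %), THF, 0 °C → rt
Reagents that add atoms: oxalyl chloride (chlorine of 7), O=C(Cl)C(=O)Cl; dimethylzinc (methyl group), C[Zn]C
Why: Acyl chloride formation followed by Negishi acylation at zerovalent palladium stops at the ketone. The organozinc does not touch the lactone or the secondary bromide, and the bridgehead position excludes ketene formation.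

Step 5
Reactants: 8 (1S,4R,6S)-4-acetyl-6-bromo-1-methyl-2-oxabicyclo[2.2.2]octan-3-one
Product: 9 (1S,4R,6S)-6-bromo-1-methyl-4-(prop-1-en-2-yl)-2-oxabicyclo[2.2.2]octan-3-one
Conditions: Ph3PCH3Br (1.3 equiv), KOtBu (1.2 equiv), THF, 0 °C; then 8, 0 °C → rt
Reagents that add atoms: methyltriphenylphosphonium bromide, C[P+](c1ccccc1)(c1ccccc1)c1ccccc1.[Br-]
Why: Wittig methylenation of a methyl ketone on a tertiary bridgehead carbon, with the ylide pre-formed from a slight deficit of base so that no free alkoxide meets the acyl-activated lactone. The hindered lactone is inert to the non-stabilised ylide at room temperature, and the bromide has no anti-periplanar hydrogen in the rigid bicycle, so E2 is not expected.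

Step 6
Reactants: 9 (1S,4R,6S)-6-bromo-1-methyl-4-(prop-1-en-2-yl)-2-oxabicyclo[2.2.2]octan-3-one; 10 but-3-en-2-one
Product: 11 (1S,4R,6S)-6-bromo-1-methyl-4-(2-methyl-5-oxohexan-2-yl)-2-oxabicyclo[2.2.2]octan-3-one
Conditions: Fe(acac)3 (30 mol %), PhSiH3, EtOH/(CH2OH)2, 60 °C
Reagents that add atoms: but-3-en-2-one, CC(=O)C=C
Why: Reductive olefin coupling by metal-hydride hydrogen atom transfer (Giese addition). An iron hydride delivers H• to the CH2 terminus of the 1,1-disubstituted alkene, the tertiary radical adds to the unhindered terminus of the enone, and the α-keto radical is reduced and protonated. The crowded carbon is the radical and not the acceptor, which is why a quaternary carbon next to a quaternary carbon is within reach; the C–Br bond and the lactone are not involved.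

Step 7
Reactants: 11 (1S,4R,6S)-6-bromo-1-methyl-4-(2-methyl-5-oxohexan-2-yl)-2-oxabicyclo[2.2.2]octan-3-one
Product: 12 3-[(1S,4R,6S)-6-bromo-1-methyl-3-oxo-2-oxabicyclo[2.2.2]octan-4-yl]-3-methylbutyl acetate
Conditions: mCPBA, CF3CO2H (0.5 equiv), CH2Cl2, 0 °C → rt
Reagents that add atoms: 3-chloroperbenzoic acid, O=C(OO)c1cccc(Cl)c1
Why: Baeyer–Villiger oxidation in which the primary alkyl group migrates in preference to methyl. This removes the surplus carbon of the enone and leaves the two-carbon arm as an acetate that tolerates the next two steps.

Step 8
Reactants: 12 3-[(1S,4R,6S)-6-bromo-1-methyl-3-oxo-2-oxabicyclo[2.2.2]octan-4-yl]-3-methylbutyl acetate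
Product: 14 3-[(1R,3S,4S)-1-acetyl-3-bromo-4-chloro-4-methylcyclohexyl]-3-methylbutyl acetate, via chloro acyl chloride 13 (not isolated)
Conditions: SOCl2, ZnCl2 (10 mol %), CH2Cl2, 40 °C; evaporate; Me2Zn, Pd(PPh3)4 (3 mol %), THF, 0 °C → rt
Reagents that add atoms: thionyl chloride, O=S(Cl)Cl; dimethylzinc, C[Zn]C
Why: Lewis-acid-assisted alkyl–oxygen cleavage of a lactone by SOCl2/ZnCl2 is a known route from γ- and δ-lactones to chloro acyl chlorides, and a tertiary alkyl–oxygen bond should ionise more easily still. The activated carboxylate leaves the tertiary carbon with help from the anti bromine, and chloride opens the re-formed bromonium ion at the position just vacated, anti to bromine, so chlorine replaces oxygen with net retention (double inversion). The Negishi acylation that follows is chosen because organozinc reagents neither eliminate nor reduce the vicinal bromochloride.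

Step 9
Reactants: 14 3-[(1R,3S,4S)-1-acetyl-3-bromo-4-chloro-4-methylcyclohexyl]-3-methylbutyl acetate
Product: 15 3-[(1S,3S,4S)-3-bromo-4-chloro-4-methyl-1-(prop-1-en-2-yl)cyclohexyl]-3-methylbutyl acetate
Conditions: Cp2Ti(μ-Cl)(μ-CH2)AlMe2 (Tebbe reagent), pyridine (cat.), THF/toluene, −40 → 0 °C
Reagents that add atoms: Tebbe reagent, C[Al-]1(C)C[Ti](C2C=CC=C2)(C2C=CC=C2)[Cl+]1
Why: Carbonyl methylenation through a titanium methylidene and an oxatitanacyclobutane is non-basic and works on hindered, enolisable ketones, so the bromochloride is not exposed to an ylide base. The ketone reacts faster than the acetate at low temperature; any methylenated acetate would be an enol ether that hydrolyses to alcohol 16 on mild acid work-up and is therefore not lost.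

Step 10
Reactants: 15 3-[(1S,3S,4S)-3-bromo-4-chloro-4-methyl-1-(prop-1-en-2-yl)cyclohexyl]-3-methylbutyl acetate
Product: 16 3-[(1S,3S,4S)-3-bromo-4-chloro-4-methyl-1-(prop-1-en-2-yl)cyclohexyl]-3-methylbutan-1-ol
Conditions: iBu2AlH, CH2Cl2, −78 °C; aq. potassium sodium tartrate
Reagents that add atoms: none
Why: Reductive cleavage of the acetate frees the primary alcohol without base, so E2 of the bromochloride is avoided. Alkyl halides and the alkene are inert to the hydride at −78 °C.

Step 11
Reactants: 16 3-[(1S,3S,4S)-3-bromo-4-chloro-4-methyl-1-(prop-1-en-2-yl)cyclohexyl]-3-methylbutan-1-ol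
Product: 17 3-[(1S,3S,4S)-3-bromo-4-chloro-4-methyl-1-(prop-1-en-2-yl)cyclohexyl]-3-methylbutanal
Conditions: Dess–Martin periodinane, NaHCO3, CH2Cl2, 0 °C → rt
Reagents that add atoms: none
Why: Dess–Martin oxidation of a primary alcohol to the aldehyde under buffered conditions. The alkene and the halides are inert.

Step 12
Reactants: 17 3-[(1S,3S,4S)-3-bromo-4-chloro-4-methyl-1-(prop-1-en-2-yl)cyclohexyl]-3-methylbutanal
Product: 18 (2S)-2-bromo-3-[(1S,3S,4S)-3-bromo-4-chloro-4-methyl-1-(prop-1-en-2-yl)cyclohexyl]-3-methylbutanal
Conditions: 4,4-dibromo-2,6-di-tert-butylcyclohexa-2,5-dienone, (S)-2-[bis(3,5-bis(trifluoromethyl)phenyl)(trimethylsilyloxy)methyl]pyrrolidine (20 mol %), PhCO2H (20 mol %), CH2Cl2/pentane, −40 °C; short silica pad, used at once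
Reagents that add atoms: 4,4-dibromo-2,6-di-tert-butylcyclohexa-2,5-dien-1-one, CC(C)(C)C1=CC(Br)(Br)C=C(C(C)(C)C)C1=O
Why: Enamine-catalysed enantioselective α-bromination of an aldehyde. The E-enamine is shielded on one face by the diarylsilyloxymethyl group and takes Br+ from the dienone on the other, so the new C–Br centre (S) is set by the catalyst. The β-carbon is quaternary, which excludes HBr elimination, and the enamine is far more nucleophilic than the hindered isopropenyl group.

Step 13
Reactants: 18 (2S)-2-bromo-3-[(1S,3S,4S)-3-bromo-4-chloro-4-methyl-1-(prop-1-en-2-yl)cyclohexyl]-3-methylbutanal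
Product: 19 (2S,3R,6S,8S,9S)-2,8-dibromo-9-chloro-1,1,9-trimethyl-5-methylidenespiro[5.5]undecan-3-ol
Conditions: Me2AlCl (1.5 equiv), CH2Cl2, −78 °C; aq. NaHCO3
Reagents that add atoms: none
Why: Type 2 intramolecular carbonyl-ene reaction. The CH2 terminus of the isopropenyl group bonds to the activated aldehyde carbon while an allylic hydrogen passes to oxygen, which closes ring A and creates the exocyclic methylene. In the chair-like transition state oxygen must be axial to reach the methyl hydrogen and the C–Br bond lies equatorial, anti to the forming C–C bond (polar Felkin–Anh), which should give the cis bromohydrin with the 3R carbinol.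

## Compound list

1 | methyl 4-methylcyclohex-3-ene-1-carboxylate (racemic) | COC(=O)C1CCC(C)=CC1 | starting material
2 | methyl chloroformate | COC(=O)Cl | starting material
3 | dimethyl 4-methylcyclohex-3-ene-1,1-dicarboxylate | COC(=O)C1(CCC(C)=CC1)C(=O)OC | intermediate
4 | 4-methylcyclohex-3-ene-1,1-dicarboxylic acid | CC1=CCC(CC1)(C(=O)O)C(=O)O | intermediate
5 | N-bromosuccinimide | O=C1CCC(=O)N1Br | starting material
6 | (1S,4R,6S)-6-bromo-1-methyl-3-oxo-2-oxabicyclo[2.2.2]octane-4-carboxylic acid | OC(=O)[C@]12CC[C@](C)(OC1=O)[C@@H](Br)C2 | intermediate
7 | (1S,4S,6S)-6-bromo-1-methyl-3-oxo-2-oxabicyclo[2.2.2]octane-4-carbonyl chloride | ClC(=O)[C@]12CC[C@](C)(OC1=O)[C@@H](Br)C2 | intermediate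
8 | (1S,4R,6S)-4-acetyl-6-bromo-1-methyl-2-oxabicyclo[2.2.2]octan-3-one | CC(=O)[C@]12CC[C@](C)(OC1=O)[C@@H](Br)C2 | intermediate
9 | (1S,4R,6S)-6-bromo-1-methyl-4-(prop-1-en-2-yl)-2-oxabicyclo[2.2.2]octan-3-one | C=C(C)[C@]12CC[C@](C)(OC1=O)[C@@H](Br)C2 | intermediate
10 | but-3-en-2-one (methyl vinyl ketone) | CC(=O)C=C | starting material
11 | (1S,4R,6S)-6-bromo-1-methyl-4-(2-methyl-5-oxohexan-2-yl)-2-oxabicyclo[2.2.2]octan-3-one | CC(=O)CCC(C)(C)[C@]12CC[C@](C)(OC1=O)[C@@H](Br)C2 | intermediate
12 | 3-[(1S,4R,6S)-6-bromo-1-methyl-3-oxo-2-oxabicyclo[2.2.2]octan-4-yl]-3-methylbutyl acetate | CC(=O)OCCC(C)(C)[C@]12CC[C@](C)(OC1=O)[C@@H](Br)C2 | intermediate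
13 | 3-[(1R,3S,4S)-3-bromo-4-chloro-1-(chlorocarbonyl)-4-methylcyclohexyl]-3-methylbutyl acetate | CC(=O)OCCC(C)(C)[C@@]1(C(=O)Cl)CC[C@](C)(Cl)[C@@H](Br)C1 | intermediate
14 | 3-[(1R,3S,4S)-1-acetyl-3-bromo-4-chloro-4-methylcyclohexyl]-3-methylbutyl acetate | CC(=O)OCCC(C)(C)[C@@]1(C(C)=O)CC[C@](C)(Cl)[C@@H](Br)C1 | intermediate
15 | 3-[(1S,3S,4S)-3-bromo-4-chloro-4-methyl-1-(prop-1-en-2-yl)cyclohexyl]-3-methylbutyl acetate | CC(=O)OCCC(C)(C)[C@@]1(C(C)=C)CC[C@](C)(Cl)[C@@H](Br)C1 | intermediate
16 | 3-[(1S,3S,4S)-3-bromo-4-chloro-4-methyl-1-(prop-1-en-2-yl)cyclohexyl]-3-methylbutan-1-ol | OCCC(C)(C)[C@@]1(C(C)=C)CC[C@](C)(Cl)[C@@H](Br)C1 | intermediate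
17 | 3-[(1S,3S,4S)-3-bromo-4-chloro-4-methyl-1-(prop-1-en-2-yl)cyclohexyl]-3-methylbutanal | O=CCC(C)(C)[C@@]1(C(C)=C)CC[C@](C)(Cl)[C@@H](Br)C1 | intermediate
18 | (2S)-2-bromo-3-[(1S,3S,4S)-3-bromo-4-chloro-4-methyl-1-(prop-1-en-2-yl)cyclohexyl]-3-methylbutanal | O=C[C@@H](Br)C(C)(C)[C@@]1(C(C)=C)CC[C@](C)(Cl)[C@@H](Br)C1 | intermediate
19 | (2S,3R,6S,8S,9S)-2,8-dibromo-9-chloro-1,1,9-trimethyl-5-methylidenespiro[5.5]undecan-3-ol | C=C1C[C@@H](O)[C@@H](Br)C(C)(C)[C@]12CC[C@](C)(Cl)[C@@H](Br)C2 | target

## Step count and least certain steps

Total: 13 steps. Longest linear sequence: 13 steps (the route is linear from 1).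

Step 3 (key step, proposed new method). The catalyst may discriminate the two carboxyl groups poorly, because they differ only in their relation to the remote ring methyl group and the second acid can compete for the basic sites of the catalyst. Some attack at C3, leading to the γ-lactone of the bicyclo[3.2.1] type, is also possible. Fallback with known chemistry: from 4, uncatalysed bromolactonisation (NBS, NaHCO3, CH2Cl2) gives racemic 6-bromo-1-methyl-3-oxo-2-oxabicyclo[2.2.2]octane-4-carboxylic acid F1. Its salt with 1-phenylethylamine (whichever enantiomer crystallises with 6), 1-phenylethylammonium (1S,4R,6S)-6-bromo-1-methyl-3-oxo-2-oxabicyclo[2.2.2]octane-4-carboxylate F2, is crystallised to a single diastereomer and acidified, which returns to the route at 6.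

Step 6. The very hindered tertiary radical may add to the enone too slowly, so that simple reduction of the alkene or oligomerisation of 10 takes over. The fallback forms the C–C bond at the unhindered alkene terminus and introduces the second methyl group afterwards. From 9, a carbonyl-ene reaction with formaldehyde ((CH2O)n, Me2AlCl, CH2Cl2, 0 °C) gives (1S,4R,6S)-6-bromo-4-(4-hydroxybut-1-en-2-yl)-1-methyl-2-oxabicyclo[2.2.2]octan-3-one F3. Acetylation (Ac2O, pyridine) gives 3-[(1S,4R,6S)-6-bromo-1-methyl-3-oxo-2-oxabicyclo[2.2.2]octan-4-yl]but-3-enyl acetate F4. Simmons–Smith cyclopropanation (Et2Zn, CH2I2) gives 2-{1-[(1S,4R,6S)-6-bromo-1-methyl-3-oxo-2-oxabicyclo[2.2.2]octan-4-yl]cyclopropyl}ethyl acetate F5. Hydrogenolysis of the unsubstituted cyclopropane bond (H2, PtO2, AcOH) then gives the gem-dimethyl group and returns to the route at 12.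

Step 8. After ionisation of the tertiary C–O bond, proton loss (elimination) or chloride attack at the secondary carbon or from the wrong face may compete with capture at the vacated position, especially at 40 °C. The primary acetate may also be partly cleaved. The fallback separates the ionisation from the acyl chloride formation and lets the stereochemical outcome be secured on an isolable acid. From 12, BCl3 (CH2Cl2, −78 → −20 °C) cleaves the tertiary alkyl–oxygen bond to (1R,3S,4S)-1-(4-acetoxy-2-methylbutan-2-yl)-3-bromo-4-chloro-4-methylcyclohexane-1-carboxylic acid F6. This is purified and converted with oxalyl chloride and catalytic DMF into 13, where the route is rejoined for the second half of step 8.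

Step 12. Enamine formation next to the quaternary carbon may be slow, and the resident stereocentres may erode the facial selectivity imposed by the catalyst. The α-bromo aldehyde may also epimerise before it is cyclised. The fallback replaces catalyst control by separation. From 17, bromination with the same bromine donor under pyrrolidine/benzoic acid catalysis gives 18 together with its C2 epimer, (2R)-2-bromo-3-[(1S,3S,4S)-3-bromo-4-chloro-4-methyl-1-(prop-1-en-2-yl)cyclohexyl]-3-methylbutanal F7. The mixture is cyclised as in step 13, and chromatography removes the ring A diastereomer (2R,3S,6S,8S,9S)-2,8-dibromo-9-chloro-1,1,9-trimethyl-5-methylidenespiro[5.5]undecan-3-ol F8, returning to the route at 19.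

Step 13. Facial selectivity at the carbinol carbon may be poor, because the axial oxygen required by the concerted path is syn-axial to a methyl group on C1. A stepwise cationic path with chloride capture, or Lewis-acid ionisation of the tertiary chloride, may also intervene. The fallback sets C3 by reduction and not by the ene transition state. From 18, the cyclisation is run to full conversion whatever its selectivity, giving 19 mixed with its C3 epimer (2S,3S,6S,8S,9S)-2,8-dibromo-9-chloro-1,1,9-trimethyl-5-methylidenespiro[5.5]undecan-3-ol F9. Dess–Martin oxidation converges both on (2S,6S,8S,9S)-2,8-dibromo-9-chloro-1,1,9-trimethyl-5-methylidenespiro[5.5]undecan-3-one F10. Reduction with iBu2AlH at −78 °C should then occur from the equatorial side, because the axial methyl group on C1 blocks the axial trajectory, and give the axial alcohol cis to the equatorial bromine, which returns to the route at 19.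

## Further compounds

F1 | step 3 | racemic 6-bromo-1-methyl-3-oxo-2-oxabicyclo[2.2.2]octane-4-carboxylic acid (6 and its enantiomer) | OC(=O)[C@]12CC[C@](C)(OC1=O)[C@@H](Br)C2.OC(=O)[C@@]12CC[C@@](C)(OC1=O)[C@H](Br)C2
F2 | step 3 | 1-phenylethylammonium (1S,4R,6S)-6-bromo-1-methyl-3-oxo-2-oxabicyclo[2.2.2]octane-4-carboxylate (hand of the amine not drawn) | [O-]C(=O)[C@]12CC[C@](C)(OC1=O)[C@@H](Br)C2.CC([NH3+])c1ccccc1
F3 | step 6 | (1S,4R,6S)-6-bromo-4-(4-hydroxybut-1-en-2-yl)-1-methyl-2-oxabicyclo[2.2.2]octan-3-one | OCCC(=C)[C@]12CC[C@](C)(OC1=O)[C@@H](Br)C2
F4 | step 6 | 3-[(1S,4R,6S)-6-bromo-1-methyl-3-oxo-2-oxabicyclo[2.2.2]octan-4-yl]but-3-enyl acetate | CC(=O)OCCC(=C)[C@]12CC[C@](C)(OC1=O)[C@@H](Br)C2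
F5 | step 6 | 2-{1-[(1S,4R,6S)-6-bromo-1-methyl-3-oxo-2-oxabicyclo[2.2.2]octan-4-yl]cyclopropyl}ethyl acetate | CC(=O)OCCC3(CC3)[C@]12CC[C@](C)(OC1=O)[C@@H](Br)C2
F6 | step 8 | (1R,3S,4S)-1-(4-acetoxy-2-methylbutan-2-yl)-3-bromo-4-chloro-4-methylcyclohexane-1-carboxylic acid | CC(=O)OCCC(C)(C)[C@@]1(C(=O)O)CC[C@](C)(Cl)[C@@H](Br)C1
F7 | step 12 | (2R)-2-bromo-3-[(1S,3S,4S)-3-bromo-4-chloro-4-methyl-1-(prop-1-en-2-yl)cyclohexyl]-3-methylbutanal | O=C[C@H](Br)C(C)(C)[C@@]1(C(C)=C)CC[C@](C)(Cl)[C@@H](Br)C1
F8 | step 12 | (2R,3S,6S,8S,9S)-2,8-dibromo-9-chloro-1,1,9-trimethyl-5-methylidenespiro[5.5]undecan-3-ol | C=C1C[C@H](O)[C@H](Br)C(C)(C)[C@]12CC[C@](C)(Cl)[C@@H](Br)C2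
F9 | step 13 | (2S,3S,6S,8S,9S)-2,8-dibromo-9-chloro-1,1,9-trimethyl-5-methylidenespiro[5.5]undecan-3-ol | C=C1C[C@H](O)[C@@H](Br)C(C)(C)[C@]12CC[C@](C)(Cl)[C@@H](Br)C2
F10 | step 13 | (2S,6S,8S,9S)-2,8-dibromo-9-chloro-1,1,9-trimethyl-5-methylidenespiro[5.5]undecan-3-one | C=C1CC(=O)[C@@H](Br)C(C)(C)[C@]12CC[C@](C)(Cl)[C@@H](Br)C2
A1 | alternative 1 | 1-methoxy-5,9-dimethylspiro[5.5]undeca-1,4,8-trien-3-one (spiro carbon as drawn) | COC1=CC(=O)C=C(C)[C@]12CCC(C)=CC2
A2 | alternative 1 | (Z)-5-(4-hydroxy-2-methoxy-6-methylphenyl)-3-methylpent-2-enyl methyl carbonate | COC(=O)OC/C=C(C)\CCc1c(C)cc(O)cc1OC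
A3 | alternative 2 | methyl 4,4,8-trimethyl-2-oxospiro[4.5]dec-7-ene-1-carboxylate (spiro carbon as drawn) | COC(=O)[C@H]1C(=O)CC(C)(C)[C@]12CCC(C)=CC2
A4 | alternative 2 | methyl 2-diazo-5-methyl-5-[(1S)-4-methylcyclohex-3-en-1-yl]-3-oxohexanoate | COC(=O)C(=[N+]=[N-])C(=O)CC(C)(C)[C@H]1CCC(C)=CC1
A5 | alternative 2 | (S)-limonene | CC1=CC[C@H](CC1)C(C)=C
A6 | alternative 3 | 1-amino-5,5-dimethylspiro[5.5]undec-1-ene-3,9-dione 9-ethylene ketal | NC1=CC(=O)CC(C)(C)C12CCC3(CC2)OCCO3
A7 | alternative 3 | 1,4-dioxaspiro[4.5]decane-8-carbonitrile | N#CC1CCC2(CC1)OCCO2
A8 | alternative 3 | mesityl oxide (4-methylpent-3-en-2-one) | CC(=O)C=C(C)C
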